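## Structural features

The target is a dearomatised acylphloroglucinol. Ring A is a six-membered carbocycle drawn as an enolised 2-acylcyclohexane-1,3-dione (C5 ketone, C6 acyl, C7 enol), fused through C4a=C8a to ring B, a 2,2-dimethyl-2H-pyran whose oxygen sits on C8a. C8 of ring A, between the C7 oxygen and C8a, is an all-carbon quaternary stereocentre (R) that carries a prenyl group and a ten-carbon chain. Both arms start with CH2, so a reagent that has to tell them apart has little to work with. The chain holds a second stereocentre, the isopropenyl-bearing methine (R), one CH2 away from C8, and ends in an (E)-2-methyl-2-enoic acid. The third stereocentre, the α-carbon of the (R)-2-methylbutanoyl group on C6, is remote from both and is the only one that can epimerise by enolisation. Fragile groups are the chromene alkene, the prenyl and isopropenyl groups (acid, electrophiles, cyclisation onto a neighbouring oxygen), and the acidic, metal-binding enolised trione. The real difficulty is twofold: C8 with defined configuration next to an open-chain methine, and, in aromatic precursors, telling apart O5 and O7, which both flank the acyl group. The key step uses the aromatic tautomeric ancestor, a 6-acyl-5,7-dihydroxy-8-prenyl-2,2-dimethylchromene. There O7–C7=C8 is the enol-ether half of an allyl aryl ether, so an allyl unit hung on O7 through a stereogenic carbinol carbon can be handed suprafacially to C8, while C6 (acyl) and C4a (ring fusion) close every other outlet.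

## Logic of the disconnections

23 ⇒ 22. Only the C–O bond of the carboxyl group is cut (acid back to ethyl ester). The free acid is kept away from the ylide and the hydride of the earlier steps. The forward step must be a hydrolysis mild enough for the chromene and the acyl stereocentre.

22 ⇒ 20 + 21. The C2=C3 bond of the enoate is cut. This removes three carbons and the only stereodefined alkene in one stroke. The forward olefination must be (E)-selective and must tolerate the acidic trione.

20 ⇒ 19. No skeletal bond is cut; the aldehyde carbon is traced to an ester carbon. This gives the acceptor needed one step earlier. The forward reduction has to stop at the aldehyde and must not touch the ring carbonyls.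

19 ⇒ 17 + 18. The bond between the chain methine and the isopropenyl carbon is cut. The methine stereocentre disappears and a planar (E)-enoate is left. The forward conjugate addition must be controlled by the catalyst, because the only resident stereocentre nearby (C8) is three atoms away.

17 ⇒ 16. The bond between C8 and the first chain carbon is cut and the bond between O7 and the former γ-carbon is restored, which re-aromatises ring A. The quaternary stereocentre is exchanged for a secondary carbinol stereocentre that can be bought by resolution. The forward [3,3] shift must pass through one chair. The bookkeeping was checked: the (S) carbinol carbon of 16 with the ester equatorial does give the C8 configuration of 23. The descriptor at C8 reads S in 17 and R from 19 on only because the ranking of the two arms changes.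

16 ⇒ 12 + 14 (through 15). The O7–C(carbinol) bond is cut. A direct etherification of the 5,7-diol would not distinguish O5 from O7 (both are flanked on two sides and both can chelate the acyl carbonyl). The precursor is therefore assembled from 12, in which O5 is silylated and O7 is the only free phenol. The forward substitution must invert cleanly at a secondary allylic α-ester carbon.

14 ⇒ 13. No bond is cut; the single enantiomer is traced to the racemate. The forward step is an enzymatic kinetic resolution.

12 ⇒ 9 (through 10 and 11). The C4–C4a bond of ring B is cut, which leaves the pyran oxygen attached to its CMe2 carbon as an aryl propargyl ether. Ring B is thereby fixed on the oxygen para to the acyl group, and on the only free ring carbon, without any choice between oxygens. The forward cascade needs heat that the silyl ether and the prenyl group survive.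

9 ⇒ 8. The O–Si bond is cut. The silyl group is placed while one phenol still has a ring CH as neighbour and the other is flanked by acyl and prenyl. The forward silylation must pick the less hindered one. Once ring B is closed this difference is gone, which is why the order is fixed.

8 ⇒ 6 + 7. The O–CMe2 ether bond is cut. The forward etherification must go to the hydroxyl para to the acyl group, the most acidic and the only one outside the hydrogen bond to the carbonyl.

6 ⇒ 4 + 5. The aryl C–CH2 bond of the prenyl group is cut. The forward C-alkylation has to stop at mono-substitution.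

4 ⇒ 1 + 2 (through 3). The aryl–acyl bond is cut, giving two commercial compounds. The forward acylation must not racemise the α-carbon of the acyl group.

## Other disconnections considered

Alternative 1: Ring B is cut at O1–C2 and at C4–C4a. This leads back to the acyl trione A2 (quaternary centre and full chain in place, acid as methyl ester) and 3-methylbut-2-enal A3. In the forward step A3 would condense at the free ring methylene of A2, and the 1-oxatriene would close by oxa-6π electrocyclisation to the methyl ester A1, one saponification away from 23.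
- In its favour: two bonds and a ring from a cheap C5 aldehyde in one step, and the acid-sensitive chromene would be made second to last. On this point the alternative is the better plan, because the chromene would never meet the rhodium step, the hydride or the ylide.
- Against it: the oxatriene can close through either oxygen flanking the methylene (the one beside the quaternary carbon, as required, or the one beside the acyl-bearing carbon). Only the hydrogen bond of the acyl group argues for the right one.
- Against it: the problem of C8 is not solved but moved into A2, whose synthesis would need the same aryl-ether logic without ring B to mark the para oxygen.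
- Comparison: structurally both plans make the same ring. Mechanistically both close it by a pericyclic step (here late, in the chosen plan early from a propargyl ether). In step count it is about equal (one annulation against etherification plus heating). In regiochemical certainty the chosen plan is ahead.

Alternative 2: The bond between a ring methylene carbon and the acyl carbonyl carbon is cut. This gives the symmetric trione A4 and (R)-2-methylbutanoic anhydride A5. A chiral 4-aminopyridine would have to acylate one of the two methylene groups selectively to give A2.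
- In its favour: the quaternary centre would be set by a catalyst. The epimerisable acyl group would arrive late, a point on which the alternative is the better plan. No aromatic oxygen has to be differentiated, where it is at least equal.
- Against it: the two methylene groups differ only through the two arms on the remote quaternary carbon, and both arms begin with CH2. The catalyst would have little to read.
- Against it: the catalyst would also have to cooperate with two resident stereocentres (chain methine, anhydride), and the acylpyridinium could erode the anhydride by enolisation.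
- Against it: A4 itself needs the chain methine set on a trione bearing two different arms, and ring B would still have to be added as in alternative 1.
- Comparison: group selection by a catalyst is less predictable here than transfer of chirality through a chair from a resolved C4 building block. The step count would be higher.

Alternative 3: The bond between the chain methine and the next methylene toward the acid is cut. The (E)-allylic chloride A7 on the dearomatised chromene core would react with (1,3-dioxolan-2-ylmethyl)magnesium bromide A8 under CuBr·SMe2 and a chiral phosphoramidite in an SN2′ sense to give the dioxolane A6. Acetal hydrolysis would then give 20.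
- In its favour: one C–C bond formation would set the methine, create the isopropenyl group and bring the aldehyde carbon in masked form. No ester reduction is needed next to the trione, and the chain is one step shorter; on the chain end-game the alternative is the better plan.
- Against it: the organomagnesium reagent would meet the acidic trione, and A8 is a sluggish nucleophile prone to β-elimination. The 2-methyl-substituted chloride is a demanding substrate for branch selectivity, and the acetal would have to be cleaved with acid beside a chromene and a prenyl group.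
- Against it, and decisive: A7 carries two nearly identical C5 arms on C8 (prenyl and 4-chloroprenyl). A Claisen delivery of the chloro arm would need a tertiary ether in which methyl and chloromethyl compete for the equatorial site, so the clean transfer of chirality is lost.
- Comparison: the structure reached (20) is the same. The mechanism is catalyst-controlled allylic substitution against catalyst-controlled conjugate addition, comparable in precedent. The gain of one step in the chain is paid for by an unsolved quaternary centre.

Key step: step 8

Assumption 1: the lipase of step 6 acetylates the (S)-alcohol of 13 faster, as it does with other 2-hydroxy esters, so the (R)-alcohol is the recovered component.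
Assumption 2: with BINAP the sense of induction in step 9 follows the usual quadrant model, in which the (S)-ligand exposes the αsi face of an (E)-acceptor; the αre face is needed, hence (R)-BINAP.

## Route

Step 1
Reactants: 1 phloroglucinol; 2 (R)-2-methylbutanoic acid
Product: 4 (R)-2-methyl-1-(2,4,6-trihydroxyphenyl)butan-1-one, via (R)-2-methylbutanoyl chloride 3 (not isolated)
Conditions: 2, (COCl)2, DMF (cat.), CH2Cl2, 0 °C to rt; then 1, AlCl3, PhNO2/CH2Cl2, 0 °C to rt
Reagents that add atoms: none
Why: Friedel–Crafts C-acylation of the most electron-rich arene available; the symmetry of 1 allows only one product, the deactivating acyl group prevents a second acylation, and the low temperature and the aluminium chelate of the product limit enolisation at the acyl stereocentre.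

Step 2
Reactants: 4 (R)-2-methyl-1-(2,4,6-trihydroxyphenyl)butan-1-one; 5 1-bromo-3-methylbut-2-ene
Product: 6 (R)-2-methyl-1-[2,4,6-trihydroxy-3-(3-methylbut-2-en-1-yl)phenyl]butan-1-one
Conditions: 5 (1.0 equiv), aq. KOH (10%), 0 °C
Reagents that add atoms: none
Why: Aromatic C-alkylation of the acylphloroglucinol anion in water, where solvation of the oxygens directs the allylic bromide to carbon (the classical C-prenylation of acylphloroglucinols); the two free ring carbons are equivalent, one equivalent of bromide limits double alkylation, and the phenoxide form suppresses enolisation of the ketone.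

Step 3
Reactants: 6 (R)-2-methyl-1-[2,4,6-trihydroxy-3-(3-methylbut-2-en-1-yl)phenyl]butan-1-one; 7 3-chloro-3-methylbut-1-yne
Product: 8 (R)-1-{2,6-dihydroxy-3-(3-methylbut-2-en-1-yl)-4-[(2-methylbut-3-yn-2-yl)oxy]phenyl}-2-methylbutan-1-one
Conditions: 7, K2CO3, KI, CuI (cat.), acetone, 55 °C
Reagents that add atoms: none
Why: Copper-assisted O-propargylation of a phenol with a tertiary propargylic chloride (Williamson-type etherification through the copper acetylide); the hydroxyl para to the acyl group is the most acidic and the only one not tied up in the hydrogen bond to the carbonyl, so it reacts selectively.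

Step 4
Reactants: 8 (R)-1-{2,6-dihydroxy-3-(3-methylbut-2-en-1-yl)-4-[(2-methylbut-3-yn-2-yl)oxy]phenyl}-2-methylbutan-1-one
Product: 9 (R)-1-{6-[(tert-butyldimethylsilyl)oxy]-2-hydroxy-3-(3-methylbut-2-en-1-yl)-4-[(2-methylbut-3-yn-2-yl)oxy]phenyl}-2-methylbutan-1-one
Conditions: TBSCl (1.05 equiv), imidazole, DMF, 0 °C
Reagents that add atoms: tert-butyldimethylsilyl chloride, CC(C)(C)[Si](C)(C)Cl
Why: Silylation of the less hindered phenol: the hydroxyl next to the ring CH has one ortho substituent, whereas the one between acyl and prenyl has two and stays behind as the chelated phenol. This is done before ring B exists because afterwards both phenols would be flanked on two sides.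

Step 5
Reactants: 9 (R)-1-{6-[(tert-butyldimethylsilyl)oxy]-2-hydroxy-3-(3-methylbut-2-en-1-yl)-4-[(2-methylbut-3-yn-2-yl)oxy]phenyl}-2-methylbutan-1-one
Product: 12 (R)-1-{5-[(tert-butyldimethylsilyl)oxy]-7-hydroxy-2,2-dimethyl-8-(3-methylbut-2-en-1-yl)-2H-chromen-6-yl}-2-methylbutan-1-one, via ortho-allenylphenol 10 (not isolated), via ortho-quinone methide 11 (not isolated)
Conditions: o-xylene, 140 °C
Reagents that add atoms: none
Why: Aryl propargyl ether Claisen rearrangement to the only free ortho carbon, enolisation, 1,5-hydrogen shift and oxa-6π electrocyclisation, the standard thermal route to 2,2-dimethyl-2H-chromenes. The ether oxygen becomes the pyran oxygen, so ring B is fused para to the acyl group with no regiochemical choice.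

Step 6
Reactants: 13 ethyl 2-hydroxybut-3-enoate (racemic)
Product: 14 ethyl (R)-2-hydroxybut-3-enoate
Conditions: vinyl acetate, Burkholderia cepacia lipase (Amano PS), t-BuOMe, 30 °C, to ca. 55% conversion
Reagents that add atoms: none
Why: Lipase-catalysed kinetic resolution of a secondary α-hydroxy ester by irreversible transesterification; the (S)-alcohol should be acetylated and the (R)-alcohol recovered, and running slightly past half conversion raises the enantiomeric purity of the recovered alcohol.

Step 7
Reactants: 12 (R)-1-{5-[(tert-butyldimethylsilyl)oxy]-7-hydroxy-2,2-dimethyl-8-(3-methylbut-2-en-1-yl)-2H-chromen-6-yl}-2-methylbutan-1-one; 14 ethyl (R)-2-hydroxybut-3-enoate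
Product: 16 ethyl (S)-2-({5-hydroxy-2,2-dimethyl-6-[(2R)-2-methylbutanoyl]-8-(3-methylbut-2-en-1-yl)-2H-chromen-7-yl}oxy)but-3-enoate, via 5-O-silyl ether 15 (not isolated)
Conditions: PPh3, DIAD, toluene, 0 °C to rt; then Et3N·3HF, THF, rt
Reagents that add atoms: none
Why: Mitsunobu etherification of the only free phenol with an activated secondary α-hydroxy ester, an SN2 process with inversion, so (R)-14 gives the (S)-ether. The neighbouring ester disfavours ionisation and so protects the stereocentre, and buffered fluoride then removes the aryl silyl ether without base.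

Step 8
Reactants: 16 ethyl (S)-2-({5-hydroxy-2,2-dimethyl-6-[(2R)-2-methylbutanoyl]-8-(3-methylbut-2-en-1-yl)-2H-chromen-7-yl}oxy)but-3-enoate
Product: 17 ethyl (2E)-4-[(8S)-7-hydroxy-2,2-dimethyl-6-[(2R)-2-methylbutanoyl]-8-(3-methylbut-2-en-1-yl)-5-oxo-5,8-dihydro-2H-chromen-8-yl]but-2-enoate
Conditions: toluene (degassed), 100 °C
Reagents that add atoms: none
Why: Concerted suprafacial [3,3]-sigmatropic shift of the allyl aryl ether (aromatic Claisen rearrangement): the bond from O7 to the carbinol carbon breaks while the terminal CH2 of the vinyl group bonds to C8, and the first-formed 6,6-disubstituted cyclohexa-2,4-dienone tautomerises through the free C5 hydroxyl to the enolised acyl trione, the sink that makes the dearomatisation downhill. The closest known reaction type is the ortho-Claisen rearrangement onto a substituted ortho carbon with 1,3-transfer of chirality from a secondary allylic ether. No ring is closed. The new stereocentre C8 is controlled by the (S) carbinol carbon: in the chair transition state the ester lies equatorial, the prenyl group on C8 (cis to O7 on the arene) is axial and C8a equatorial, so the CH2 terminus reaches the face of C8 that gives the configuration of the target (descriptor S in 17 because here the prenyl arm outranks the new arm), and the same arrangement makes the new alkene (E). The step needs site and face selectivity: C8 is the only productive terminus because C6 carries the acyl group and the para position C4a is the ring fusion, so a shift to either gives a dienone that cannot enolise and can only revert, and face selectivity rests on the equatorial preference of the ester together with the chair preference of aromatic Claisen rearrangements. The ester on the carbinol carbon also disfavours ionisation to an allyl cation, which would erase the stereochemical information, and the unsubstituted CH2 terminus keeps the bond to the quaternary carbon unhindered.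

Step 9
Reactants: 17 ethyl (2E)-4-[(8S)-7-hydroxy-2,2-dimethyl-6-[(2R)-2-methylbutanoyl]-8-(3-methylbut-2-en-1-yl)-5-oxo-5,8-dihydro-2H-chromen-8-yl]but-2-enoate; 18 4,4,5,5-tetramethyl-2-(prop-1-en-2-yl)-1,3,2-dioxaborolane
Product: 19 ethyl (3S)-3-{[(8R)-7-hydroxy-2,2-dimethyl-6-[(2R)-2-methylbutanoyl]-8-(3-methylbut-2-en-1-yl)-5-oxo-5,8-dihydro-2H-chromen-8-yl]methyl}-4-methylpent-4-enoate
Conditions: 18 (4 equiv), Rh(acac)(C2H4)2 (5 mol %), (R)-BINAP (6 mol %), KOH (1.1 equiv), 1,4-dioxane/H2O (10:1), 90 °C; aq. HCl work-up
Reagents that add atoms: none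
Why: Rhodium-catalysed asymmetric conjugate addition of an alkenylboron reagent to an (E)-enoate (Hayashi–Miyaura reaction): transmetalation to an alkenylrhodium, insertion of the enoate and hydrolysis of the rhodium enolate. The ligand sets the new methine stereocentre by delivering the isopropenyl group to the αre face; the trione travels as its potassium enolate, which is neither acidic nor electrophilic.

Step 10
Reactants: 19 ethyl (3S)-3-{[(8R)-7-hydroxy-2,2-dimethyl-6-[(2R)-2-methylbutanoyl]-8-(3-methylbut-2-en-1-yl)-5-oxo-5,8-dihydro-2H-chromen-8-yl]methyl}-4-methylpent-4-enoate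
Product: 20 (3S)-3-{[(8R)-7-hydroxy-2,2-dimethyl-6-[(2R)-2-methylbutanoyl]-8-(3-methylbut-2-en-1-yl)-5-oxo-5,8-dihydro-2H-chromen-8-yl]methyl}-4-methylpent-4-enal
Conditions: i-Bu2AlH (2.2 equiv), CH2Cl2, −78 °C; aq. potassium sodium tartrate
Reagents that add atoms: none
Why: Partial reduction of an ester to the aldehyde by i-Bu2AlH at −78 °C through the aluminium hemiacetal, which does not collapse until the quench. The first equivalent turns the acidic enol into an aluminium enolate, which shields the ring carbonyls and the acyl ketone from hydride.

Step 11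
Reactants: 20 (3S)-3-{[(8R)-7-hydroxy-2,2-dimethyl-6-[(2R)-2-methylbutanoyl]-8-(3-methylbut-2-en-1-yl)-5-oxo-5,8-dihydro-2H-chromen-8-yl]methyl}-4-methylpent-4-enal; 21 ethyl 2-(triphenylphosphoranylidene)propanoate
Product: 22 ethyl (2E,5R)-5-{[(8R)-7-hydroxy-2,2-dimethyl-6-[(2R)-2-methylbutanoyl]-8-(3-methylbut-2-en-1-yl)-5-oxo-5,8-dihydro-2H-chromen-8-yl]methyl}-2,6-dimethylhepta-2,6-dienoate
Conditions: 21 (2.5 equiv), toluene, 50 °C
Reagents that add atoms: none
Why: Wittig olefination with a stabilised ylide, which gives the (E)-trisubstituted enoate; the excess covers the equivalent of ylide that the acidic trione protonates, and nothing else in 20 is electrophilic toward it.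

Step 12
Reactants: 22 ethyl (2E,5R)-5-{[(8R)-7-hydroxy-2,2-dimethyl-6-[(2R)-2-methylbutanoyl]-8-(3-methylbut-2-en-1-yl)-5-oxo-5,8-dihydro-2H-chromen-8-yl]methyl}-2,6-dimethylhepta-2,6-dienoate
Product: 23 (2E,5R)-5-{[(8R)-7-hydroxy-2,2-dimethyl-6-[(2R)-2-methylbutanoyl]-8-(3-methylbut-2-en-1-yl)-5-oxo-5,8-dihydro-2H-chromen-8-yl]methyl}-2,6-dimethylhepta-2,6-dienoic acid
Conditions: LiOH, THF/MeOH/H2O, rt; then 1 M HCl to pH 3, 0 °C
Reagents that add atoms: lithium hydroxide (aqueous), [Li+].[OH-]
Why: Saponification of the ethyl ester; under the basic conditions the trione is an enolate, which keeps hydroxide away from the ring and from the acyl stereocentre, and brief cold acidification frees the acid without harming the chromene or the prenyl group.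

## Compound list

1 | phloroglucinol (benzene-1,3,5-triol) | Oc1cc(O)cc(O)c1 | starting material
2 | (R)-2-methylbutanoic acid | CC[C@@H](C)C(=O)O | starting material
3 | (R)-2-methylbutanoyl chloride | CC[C@@H](C)C(=O)Cl | intermediate (not isolated)
4 | (R)-2-methyl-1-(2,4,6-trihydroxyphenyl)butan-1-one | CC[C@@H](C)C(=O)c1c(O)cc(O)cc1O | intermediate
5 | 1-bromo-3-methylbut-2-ene (prenyl bromide) | CC(C)=CCBr | starting material
6 | (R)-2-methyl-1-[2,4,6-trihydroxy-3-(3-methylbut-2-en-1-yl)phenyl]butan-1-one | CC[C@@H](C)C(=O)c1c(O)cc(O)c(CC=C(C)C)c1O | intermediate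
7 | 3-chloro-3-methylbut-1-yne | C#CC(C)(C)Cl | starting material
8 | (R)-1-{2,6-dihydroxy-3-(3-methylbut-2-en-1-yl)-4-[(2-methylbut-3-yn-2-yl)oxy]phenyl}-2-methylbutan-1-one | CC[C@@H](C)C(=O)c1c(O)cc(OC(C)(C)C#C)c(CC=C(C)C)c1O | intermediate
9 | (R)-1-{6-[(tert-butyldimethylsilyl)oxy]-2-hydroxy-3-(3-methylbut-2-en-1-yl)-4-[(2-methylbut-3-yn-2-yl)oxy]phenyl}-2-methylbutan-1-one (silyl ether on the hydroxyl whose ring neighbour is CH) | CC[C@@H](C)C(=O)c1c(O[Si](C)(C)C(C)(C)C)cc(OC(C)(C)C#C)c(CC=C(C)C)c1O | intermediate
10 | (R)-1-{6-[(tert-butyldimethylsilyl)oxy]-2,4-dihydroxy-5-(3-methylbuta-1,2-dien-1-yl)-3-(3-methylbut-2-en-1-yl)phenyl}-2-methylbutan-1-one (ortho-allenylphenol) | CC[C@@H](C)C(=O)c1c(O[Si](C)(C)C(C)(C)C)c(C=C=C(C)C)c(O)c(CC=C(C)C)c1O | intermediate (not isolated)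
11 | ortho-quinone methide from 10 by 1,5-hydrogen shift: 2-acyl-3-silyloxy-4-(3-methylbut-2-en-1-ylidene)-6-prenyl-1-hydroxycyclohexa-1,5-dien-5-one skeleton, acyl = (R)-2-methylbutanoyl | CC[C@@H](C)C(=O)C1=C(O[Si](C)(C)C(C)(C)C)C(=CC=C(C)C)C(=O)C(CC=C(C)C)=C1O | intermediate (not isolated)
12 | (R)-1-{5-[(tert-butyldimethylsilyl)oxy]-7-hydroxy-2,2-dimethyl-8-(3-methylbut-2-en-1-yl)-2H-chromen-6-yl}-2-methylbutan-1-one | CC1(C)C=Cc2c(O[Si](C)(C)C(C)(C)C)c(C(=O)[C@H](C)CC)c(O)c(CC=C(C)C)c2O1 | intermediate
13 | ethyl 2-hydroxybut-3-enoate (racemic) | C=CC(O)C(=O)OCC | starting material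
14 | ethyl (R)-2-hydroxybut-3-enoate | C=C[C@@H](O)C(=O)OCC | intermediate
15 | ethyl (S)-2-({5-[(tert-butyldimethylsilyl)oxy]-2,2-dimethyl-6-[(2R)-2-methylbutanoyl]-8-(3-methylbut-2-en-1-yl)-2H-chromen-7-yl}oxy)but-3-enoate | CC1(C)C=Cc2c(O[Si](C)(C)C(C)(C)C)c(C(=O)[C@H](C)CC)c(O[C@@H](C=C)C(=O)OCC)c(CC=C(C)C)c2O1 | intermediate (not isolated)
16 | ethyl (S)-2-({5-hydroxy-2,2-dimethyl-6-[(2R)-2-methylbutanoyl]-8-(3-methylbut-2-en-1-yl)-2H-chromen-7-yl}oxy)but-3-enoate | CC1(C)C=Cc2c(O)c(C(=O)[C@H](C)CC)c(O[C@@H](C=C)C(=O)OCC)c(CC=C(C)C)c2O1 | intermediate
17 | ethyl (2E)-4-[(8S)-7-hydroxy-2,2-dimethyl-6-[(2R)-2-methylbutanoyl]-8-(3-methylbut-2-en-1-yl)-5-oxo-5,8-dihydro-2H-chromen-8-yl]but-2-enoate | CCOC(=O)/C=C/C[C@]1(CC=C(C)C)C(O)=C(C(=O)[C@H](C)CC)C(=O)C2=C1OC(C)(C)C=C2 | intermediate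
18 | 4,4,5,5-tetramethyl-2-(prop-1-en-2-yl)-1,3,2-dioxaborolane | C=C(C)B1OC(C)(C)C(C)(C)O1 | starting material
19 | ethyl (3S)-3-{[(8R)-7-hydroxy-2,2-dimethyl-6-[(2R)-2-methylbutanoyl]-8-(3-methylbut-2-en-1-yl)-5-oxo-5,8-dihydro-2H-chromen-8-yl]methyl}-4-methylpent-4-enoate | C=C(C)[C@H](CC(=O)OCC)C[C@]1(CC=C(C)C)C(O)=C(C(=O)[C@H](C)CC)C(=O)C2=C1OC(C)(C)C=C2 | intermediate
20 | (3S)-3-{[(8R)-7-hydroxy-2,2-dimethyl-6-[(2R)-2-methylbutanoyl]-8-(3-methylbut-2-en-1-yl)-5-oxo-5,8-dihydro-2H-chromen-8-yl]methyl}-4-methylpent-4-enal | C=C(C)[C@H](CC=O)C[C@]1(CC=C(C)C)C(O)=C(C(=O)[C@H](C)CC)C(=O)C2=C1OC(C)(C)C=C2 | intermediate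
21 | ethyl 2-(triphenylphosphoranylidene)propanoate | CCOC(=O)C(C)=P(c1ccccc1)(c1ccccc1)c1ccccc1 | starting material
22 | ethyl (2E,5R)-5-{[(8R)-7-hydroxy-2,2-dimethyl-6-[(2R)-2-methylbutanoyl]-8-(3-methylbut-2-en-1-yl)-5-oxo-5,8-dihydro-2H-chromen-8-yl]methyl}-2,6-dimethylhepta-2,6-dienoate | C=C(C)[C@H](C/C=C(\C)C(=O)OCC)C[C@]1(CC=C(C)C)C(O)=C(C(=O)[C@H](C)CC)C(=O)C2=C1OC(C)(C)C=C2 | intermediate
23 | (2E,5R)-5-{[(8R)-7-hydroxy-2,2-dimethyl-6-[(2R)-2-methylbutanoyl]-8-(3-methylbut-2-en-1-yl)-5-oxo-5,8-dihydro-2H-chromen-8-yl]methyl}-2,6-dimethylhepta-2,6-dienoic acid (CNP0184919.1) | C=C(C)[C@H](C/C=C(\C)C(=O)O)C[C@]1(CC=C(C)C)C(O)=C(C(=O)[C@H](C)CC)C(=O)C2=C1OC(C)(C)C=C2 | target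

## Step count and least certain steps

Total: 12 steps. Longest linear sequence: 11 steps (1 → 4 → 6 → 8 → 9 → 12 → 16 → 17 → 19 → 20 → 22 → 23); the resolution of 13 is a one-step side branch.

Step 8 (key step). The most likely failure is incomplete transfer of configuration: a chair with the ester axial, or a boat, would feed the C8 epimer (partly as the (Z)-enoate). Prolonged heating could also let the dienone revert and re-enter through the less selective pathway. The ester is only a medium-sized group, so the equatorial preference is real but not overwhelming.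
- Fallback: dearomative C-alkylation in place of the sigmatropic shift, setting out from 12.
- Fluoride cleavage of the silyl ether would give the diol (R)-1-[5,7-dihydroxy-2,2-dimethyl-8-(3-methylbut-2-en-1-yl)-2H-chromen-6-yl]-2-methylbutan-1-one F1.
- Its dilithium salt (LiN(SiMe3)2, THF, −78 to 0 °C) would be alkylated with ethyl (E)-4-bromobut-2-enoate at C8, the only ring carbon that is neither acylated nor part of the ring fusion. This is the classical C-alkylation that turns 3,5-dialkylated acylphloroglucinols into 4,4-dialkyl triones.
- Without a controlling element both C8 epimers should form: 17 and ethyl (2E)-4-[(8R)-7-hydroxy-2,2-dimethyl-6-[(2R)-2-methylbutanoyl]-8-(3-methylbut-2-en-1-yl)-5-oxo-5,8-dihydro-2H-chromen-8-yl]but-2-enoate F2. They are diastereomers because of the acyl stereocentre and would be separated by chromatography. The route is rejoined at 17.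

Step 7. The most likely failure is slow or misdirected substitution. The phenol is chelated and flanked on both sides, so attack at the secondary carbinol carbon may lose to attack at the terminal alkene carbon (SN2′). The doubly activated α-proton of the product may also be removed, with drift of the double bond into conjugation or loss of configuration.
- Fallback: a saturated surrogate that has neither an allylic terminus nor an allylic α-proton, setting out from 12.
- Ethyl (R)-2-hydroxy-4-(phenylselanyl)butanoate F3 would be made from commercial (R)-3-hydroxyoxolan-2-one by ring opening with PhSeNa and ethylation of the carboxylate with EtI.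
- The same Mitsunobu conditions with 12 would give ethyl (S)-2-({5-[(tert-butyldimethylsilyl)oxy]-2,2-dimethyl-6-[(2R)-2-methylbutanoyl]-8-(3-methylbut-2-en-1-yl)-2H-chromen-7-yl}oxy)-4-(phenylselanyl)butanoate F4.
- Oxidation with H2O2 at 0 °C would give the selenoxide ethyl (S)-2-({5-[(tert-butyldimethylsilyl)oxy]-2,2-dimethyl-6-[(2R)-2-methylbutanoyl]-8-(3-methylbut-2-en-1-yl)-2H-chromen-7-yl}oxy)-4-(phenylseleninyl)butanoate F5. Its syn-elimination at room temperature unveils the vinyl group under neutral conditions.
- The route is rejoined at 15, which is desilylated to 16 as in step 7.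

Step 9. The most likely failure is slow insertion at a β-carbon that carries a neopentyl-type substituent, combined with retention of rhodium by the diketonate of the substrate, so that protodeboronation of the alkenyl donor outruns addition. A mismatched pairing of ligand and C8 would show up as poor facial selectivity.
- Fallback: stoichiometric organocopper addition with separation of epimers, setting out from 17.
- After deprotonation of the trione with LiN(SiMe3)2 (1 equiv), (CH2=C(CH3))2CuLi with TMSCl in THF at −78 °C would add the isopropenyl group in the known Gilman manner.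
- Without catalyst control both methine epimers are expected: 19 and ethyl (3R)-3-{[(8R)-7-hydroxy-2,2-dimethyl-6-[(2R)-2-methylbutanoyl]-8-(3-methylbut-2-en-1-yl)-5-oxo-5,8-dihydro-2H-chromen-8-yl]methyl}-4-methylpent-4-enoate F6. They would be separated by chromatography. The route is rejoined at 19.

Step 10. The most likely failure is over-reduction: collapse of the aluminium hemiacetal before the quench releases aldehyde in the presence of hydride and leads on to the alcohol. Incomplete enolate formation would expose a ring carbonyl.
- Fallback: two-stage redox adjustment, setting out from 19.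
- Full reduction with LiBH4 (THF, 0 °C to rt, the first equivalent forming the enolate) would give (3S)-3-{[(8R)-7-hydroxy-2,2-dimethyl-6-[(2R)-2-methylbutanoyl]-8-(3-methylbut-2-en-1-yl)-5-oxo-5,8-dihydro-2H-chromen-8-yl]methyl}-4-methylpent-4-en-1-ol F7.
- Oxidation of the primary alcohol with n-Pr4N[RuO4] (cat.) and N-methylmorpholine N-oxide in CH2Cl2 would give 20, where the route is rejoined.

## Further compounds

F1 | step 8 | (R)-1-[5,7-dihydroxy-2,2-dimethyl-8-(3-methylbut-2-en-1-yl)-2H-chromen-6-yl]-2-methylbutan-1-one | CC1(C)C=Cc2c(O)c(C(=O)[C@H](C)CC)c(O)c(CC=C(C)C)c2O1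
F2 | step 8 | ethyl (2E)-4-[(8R)-7-hydroxy-2,2-dimethyl-6-[(2R)-2-methylbutanoyl]-8-(3-methylbut-2-en-1-yl)-5-oxo-5,8-dihydro-2H-chromen-8-yl]but-2-enoate (C8 epimer of 17) | CCOC(=O)/C=C/C[C@@]1(CC=C(C)C)C(O)=C(C(=O)[C@H](C)CC)C(=O)C2=C1OC(C)(C)C=C2
F3 | step 7 | ethyl (R)-2-hydroxy-4-(phenylselanyl)butanoate | CCOC(=O)[C@H](O)CC[Se]c1ccccc1
F4 | step 7 | ethyl (S)-2-({5-[(tert-butyldimethylsilyl)oxy]-2,2-dimethyl-6-[(2R)-2-methylbutanoyl]-8-(3-methylbut-2-en-1-yl)-2H-chromen-7-yl}oxy)-4-(phenylselanyl)butanoate | CC1(C)C=Cc2c(O[Si](C)(C)C(C)(C)C)c(C(=O)[C@H](C)CC)c(O[C@@H](CC[Se]c3ccccc3)C(=O)OCC)c(CC=C(C)C)c2O1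
F5 | step 7 | ethyl (S)-2-({5-[(tert-butyldimethylsilyl)oxy]-2,2-dimethyl-6-[(2R)-2-methylbutanoyl]-8-(3-methylbut-2-en-1-yl)-2H-chromen-7-yl}oxy)-4-(phenylseleninyl)butanoate | CC1(C)C=Cc2c(O[Si](C)(C)C(C)(C)C)c(C(=O)[C@H](C)CC)c(O[C@@H](CC[Se](=O)c3ccccc3)C(=O)OCC)c(CC=C(C)C)c2O1
F6 | step 9 | ethyl (3R)-3-{[(8R)-7-hydroxy-2,2-dimethyl-6-[(2R)-2-methylbutanoyl]-8-(3-methylbut-2-en-1-yl)-5-oxo-5,8-dihydro-2H-chromen-8-yl]methyl}-4-methylpent-4-enoate (methine epimer of 19) | C=C(C)[C@@H](CC(=O)OCC)C[C@]1(CC=C(C)C)C(O)=C(C(=O)[C@H](C)CC)C(=O)C2=C1OC(C)(C)C=C2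
F7 | step 10 | (3S)-3-{[(8R)-7-hydroxy-2,2-dimethyl-6-[(2R)-2-methylbutanoyl]-8-(3-methylbut-2-en-1-yl)-5-oxo-5,8-dihydro-2H-chromen-8-yl]methyl}-4-methylpent-4-en-1-ol | C=C(C)[C@H](CCO)C[C@]1(CC=C(C)C)C(O)=C(C(=O)[C@H](C)CC)C(=O)C2=C1OC(C)(C)C=C2
A1 | alternative 1 | methyl (2E,5R)-5-{[(8R)-7-hydroxy-2,2-dimethyl-6-[(2R)-2-methylbutanoyl]-8-(3-methylbut-2-en-1-yl)-5-oxo-5,8-dihydro-2H-chromen-8-yl]methyl}-2,6-dimethylhepta-2,6-dienoate (methyl ester of 23) | C=C(C)[C@H](C/C=C(\C)C(=O)OC)C[C@]1(CC=C(C)C)C(O)=C(C(=O)[C@H](C)CC)C(=O)C2=C1OC(C)(C)C=C2
A2 | alternative 2 | methyl (2E,5R)-5-{[(1R)-2-hydroxy-3-[(2R)-2-methylbutanoyl]-1-(3-methylbut-2-en-1-yl)-4,6-dioxocyclohex-2-en-1-yl]methyl}-2,6-dimethylhepta-2,6-dienoate (2-acyl-4,4-dialkylcyclohexane-1,3,5-trione, enol form) | C=C(C)[C@H](C/C=C(\C)C(=O)OC)C[C@]1(CC=C(C)C)C(O)=C(C(=O)[C@H](C)CC)C(=O)CC1=O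
A3 | alternative 1 | 3-methylbut-2-enal | CC(C)=CC=O
A4 | alternative 2 | methyl (2E,5R)-2,6-dimethyl-5-{[1-(3-methylbut-2-en-1-yl)-2,4,6-trioxocyclohexyl]methyl}hepta-2,6-dienoate (symmetric trione) | C=C(C)[C@H](C/C=C(\C)C(=O)OC)CC1(CC=C(C)C)C(=O)CC(=O)CC1=O
A5 | alternative 2 | (R)-2-methylbutanoic anhydride | CC[C@@H](C)C(=O)OC(=O)[C@H](C)CC
A6 | alternative 3 | (8R)-8-[(2S)-2-(1,3-dioxolan-2-ylmethyl)-3-methylbut-3-en-1-yl]-7-hydroxy-2,2-dimethyl-6-[(2R)-2-methylbutanoyl]-8-(3-methylbut-2-en-1-yl)-2H-chromen-5(8H)-one | C=C(C)[C@H](CC1OCCO1)C[C@]2(CC=C(C)C)C(O)=C(C(=O)[C@H](C)CC)C(=O)C3=C2OC(C)(C)C=C3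
A7 | alternative 3 | (8R)-8-[(2E)-4-chloro-3-methylbut-2-en-1-yl]-7-hydroxy-2,2-dimethyl-6-[(2R)-2-methylbutanoyl]-8-(3-methylbut-2-en-1-yl)-2H-chromen-5(8H)-one | ClC/C(C)=C/C[C@]1(CC=C(C)C)C(O)=C(C(=O)[C@H](C)CC)C(=O)C2=C1OC(C)(C)C=C2
A8 | alternative 3 | (1,3-dioxolan-2-ylmethyl)magnesium bromide | Br[Mg]CC1OCCO1
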